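If the electrophile loses the same factor in each equal stretch of time, a logarithmic scale lets one number carry its decay, and I look for that number in the earlier runs.

| flask | electrophile | nucleophile | free base | remark | time |
|---|---|---|---|---|---|
| ochre | 0.010 M | 0.020 M | 0.0060 M | run made earlier |  |
| red | 0.010 M | 0.020 M | 0.0090 M | run made earlier |  |
| blue | 0.020 M | 0.020 M | 0.012 M | run made earlier |  |
| flask | 0.010 M | 0.0200 M | 0.0120 M |  | 10 d |

| run | time / d | electrophile / % | target / % |
|---|---|---|---|
| ochre | 1.67 | 26 | 24 |
| ochre | 3.00 | 13 | 25 |
| ochre | 5.00 | 1 | 23 |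
| ochre | 6.00 | 4 | 23 |
| ochre | 8.00 | 0 | 22 |
| ochre | 10.0 | 0 | 23 |
| ochre | 12.0 | 1 | 21 |
| red | 0.625 | 54 | 27 |
| red | 1.67 | 27 | 26 |
| red | 3.00 | 11 | 25 |
| red | 5.00 | 3 | 22 |
| red | 8.00 | 2 | 24 |
| red | 10.0 | 0 | 23 |
| red | 12.0 | 0 | 21 |
| blue | 1.04 | 40 | 14 |
| blue | 3.00 | 17 | 11 |
| blue | 6.00 | 4 | 8 |
| blue | 8.00 | 2 | 5 |
| blue | 12.0 | 0 | 9 |

(each reading ± 1.5 percentage points)

- the earlier runs do not show how much of nucleophile is bound; that part of a forecast is a guess

* part of the electrophile that has reacted at 10 d
* share of free nucleophile in free nucleophile and protonated nucleophile together, at 10 d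

The ochre and red runs charge electrophile and nucleophile as the flask does. At 3.00 d they read 13% and 11% of the electrophile, a mean of 12.0%. Stretched to 10 d, that fall gives 3.07. I call this number the decades of decay: the powers of ten by which a first-order electrophile falls in the flask's whole time. Read so, I expect 0.0851% to be left in the flask, and I commit to c near 99.9%.

Is one number enough? The readings at 1.67 d, 26% and 27%, stretched the same way, give 3.45, more than 3.07, so the decay seems to slow a little. The two runs differ in free base, yet their readings at 3.00 d part by 2 percentage points with a scatter of 1.5 points. For c the number serves. For fr it says nothing: no reading shows bound nucleophile, and I have no figure of my own.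

The forecast puts c at 99.7% (98% to 100%) and fr at 70% (30% to 95%), saying of the latter: “This is a guess, so the range is wide”.

The flask gives 99.9% for c and 77.4% for fr.

    electrophile + nucleophile → acid set free + target (k = 0.0400 M⁻¹ min⁻¹)
    nucleophile + acid set free ⇌ protonated nucleophile, settled at all times (K = 1.50 × 10⁵ M⁻¹)
    acid set free + free base ⇌ salt of the base, settled at all times (K = 3.40 × 10⁵ M⁻¹)
    target → over-reaction product (k = 6.60 × 10⁻⁷ min⁻¹)
    electrophile + target → side product (k = 0.0940 M⁻¹ min⁻¹)
    nucleophile ⇌ dormant form (K = 1.50, k = 7.80 × 10⁻⁴ min⁻¹)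

At 10.0 d the flask holds 0.144% of its electrophile, which is 2.84 decades against my 3.07. The electrophile's half-life by its step with the nucleophile, 0.87 d at 0.217 d, is short against the 10 d of standing. The neighbour flask with 0.030 M of free base leaves 0.11% of its electrophile, 2.96 decades, while its fr rises to 90.6%.

Readings and results stem from a simulated flask with made-up constants; scatter was added.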